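**Retrosynthetic overview**
- Feature: on ring A the oxygen-bearing C8a and the acyl-bearing C4a are neighbours, framed by the C8 benzyl carbon and the C5 oxygen. This is the footprint of a 3-alkoxy-6-benzyl aryne that has taken up O and C(=O) across its triple bond.
- Key disconnection: ring C, the only ring made, is cut at O–C8a, C4a–C4 and O1–C2. This gives a ring A silyl aryl triflate and 3-(4-methoxyphenyl)propiolic acid.
- The silyl triflate goes back through carbamate-directed ortho-silylation to an ortho-benzylphenol, and that to 2-hydroxy-4,6-dimethoxybenzaldehyde plus an anisyl Grignard reagent (addition, ionic reduction).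
- End game: C3 hydroxylation by lithiation, borylation and oxidation, then cleavage of the four methyl ethers. Ring A, ring B and the benzyl ring are bought.

Key step: step 6

Assumption: 2 is used as its commercial THF solution (otherwise made from 4-bromoanisole and Mg). The target has no stereocenter; the only one on the way (in 3, racemic) is removed in step 2.

**Route**

Step 1
Reactants: 1 2-hydroxy-4,6-dimethoxybenzaldehyde; 2 4-methoxyphenylmagnesium bromide
Product: 3 racemic 2-[hydroxy(4-methoxyphenyl)methyl]-3,5-dimethoxyphenol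
Conditions: 2 (3 equiv), THF, 0 °C → rt; sat. aq. NH4Cl; crude 3 used directly
Reagents that add atoms: none
Why: Grignard 1,2-addition to the aldehyde, in which the first equivalent of 2 only deprotonates the phenol and the ArOMgBr-chelated aldehyde should still accept a second equivalent to give the racemic benzhydrol, whose stereocenter is removed in step 2.

Step 2
Reactants: 3 racemic 2-[hydroxy(4-methoxyphenyl)methyl]-3,5-dimethoxyphenol
Product: 4 3,5-dimethoxy-2-(4-methoxybenzyl)phenol
Conditions: Et3SiH, CF3CO2H, CH2Cl2, 0 °C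
Reagents that add atoms: none
Why: Ionic hydrogenation, in which CF3CO2H ionises the doubly benzylic carbinol (flanked by ortho and para oxygen donors) to an ortho-quinone methide/benzhydryl cation that should take hydride from Et3SiH faster than it alkylates another arene.

Step 3
Reactants: 4 3,5-dimethoxy-2-(4-methoxybenzyl)phenol
Product: 5 3,5-dimethoxy-2-(4-methoxybenzyl)phenyl N-isopropylcarbamate
Conditions: iPrNCO, Et3N (cat.), CH2Cl2, rt
Reagents that add atoms: isopropyl isocyanate CC(C)N=C=O
Why: Amine-catalysed addition of the phenol O–H across the isocyanate (carbamoylation) should give a secondary carbamate that directs metalation and can later be cleaved under mild base.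

Step 4
Reactants: 5 3,5-dimethoxy-2-(4-methoxybenzyl)phenyl N-isopropylcarbamate
Product: 9 3,5-dimethoxy-2-(4-methoxybenzyl)-6-(trimethylsilyl)phenyl N-isopropylcarbamate, via N-silyl carbamate 6 (not isolated), via aryllithium 7 (not isolated), via N-silyl C-silyl carbamate 8 (not isolated)
Conditions: TBSOTf, TMEDA, Et2O, 0 °C → rt; n-BuLi, TMEDA, −78 °C; Me3SiCl, −78 °C → rt; aq. NaHSO4
Reagents that add atoms: chlorotrimethylsilane C[Si](C)(C)Cl
Why: Directed ortho-metalation, in which in situ N-silylation masks the carbamate N–H and n-BuLi/TMEDA should then remove C6–H (the ring proton between the carbamate, the strongest director present, and the C5 methoxy group) in preference to C4–H and the diarylmethane CH2, Me3SiCl trapping aryllithium 7 at −78 °C before an anionic Fries shift can set in and the N–Si bond being hydrolysed in the acidic work-up.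

Step 5
Reactants: 9 3,5-dimethoxy-2-(4-methoxybenzyl)-6-(trimethylsilyl)phenyl N-isopropylcarbamate
Product: 11 3,5-dimethoxy-2-(4-methoxybenzyl)-6-(trimethylsilyl)phenyl trifluoromethanesulfonate, via silyl phenol 10 (not isolated)
Conditions: DBU, Et2NH, MeCN, 40 °C; then PhN(SO2CF3)2, rt
Reagents that add atoms: N-phenylbis(trifluoromethanesulfonimide) O=S(=O)(N(c1ccccc1)S(=O)(=O)C(F)(F)F)C(F)(F)F
Why: E1cB cleavage of the N–H carbamate by DBU (the departing isocyanate is scavenged by Et2NH) frees the phenoxide, which should be sulfonylated in the same flask by the mild triflyl donor under base, so that the electron-rich aryl–Si bond never meets acid.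

Step 6
Reactants: 11 3,5-dimethoxy-2-(4-methoxybenzyl)-6-(trimethylsilyl)phenyl trifluoromethanesulfonate; 12 3-(4-methoxyphenyl)propiolic acid
Product: 16 5,7-dimethoxy-8-(4-methoxybenzyl)-2-(4-methoxyphenyl)-4H-chromen-4-one, via aryne 13 (not isolated), via aryl ester anion 14 (not isolated), via hydroxyaryl ynone 15 (not isolated)
Conditions: CsF (4 equiv), 11 (1.5 equiv), THF, 125 °C, sealed tube
Reagents that add atoms: none
Why: Fluoride attacks silicon in 11 and triflate leaves (1,2-elimination) to give aryne 13; the carboxylate oxygen of the RCO2Cs salt of 12 adds to the aryne carbon that becomes C8a, the aryl anion 14 so formed at C4a attacks its own ester carbonyl through a four-membered alkoxide, and ring-opening moves the acyl group onto carbon (C4a–C4), leaving phenoxide 15. This is the known insertion of arynes into the C–O bond of carboxylic acids (formally an anionic Fries-type O-to-C acyl shift), which with arylpropiolic acids runs on to flavones. Ring C should then close by 6-endo-dig oxa-Michael addition of the C8a phenoxide to the β-carbon of the ynone (O1–C2), the allenolate being protonated at C3. No stereocenter is formed. The step needs regioselective addition to the unsymmetrical aryne: the C5 methoxy group, by its inductive pull and the distortion it imposes, makes the remote aryne carbon the electrophilic one and stabilises negative charge ortho to itself, so oxygen should go to C8a and the acyl group to C4a, the small oxygen nucleophile tolerating the neighbouring C8 benzyl group. Because ring A only ever carries this one free oxygen, closure cannot give the 6-benzyl isomer.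

Step 7
Reactants: 16 5,7-dimethoxy-8-(4-methoxybenzyl)-2-(4-methoxyphenyl)-4H-chromen-4-one
Product: 19 3-hydroxy-5,7-dimethoxy-8-(4-methoxybenzyl)-2-(4-methoxyphenyl)-4H-chromen-4-one, via 3-lithioflavone 17 (not isolated), via C3 boronate 18 (not isolated)
Conditions: LiN(iPr)2, THF, −78 °C; B(OMe)3, −78 → 0 °C; AcOH, 30% aq. H2O2, 0 °C → rt
Reagents that add atoms: hydrogen peroxide OO
Why: Amide-base deprotonation of the flavone at C3 (the vinylic proton next to the carbonyl), borylation and oxidative 1,2-migration of carbon from boron to oxygen (boronate oxidation) is an established way from flavones to flavonols, and at −78 °C the diarylmethane CH2 should be too slow to compete.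

Step 8
Reactants: 19 3-hydroxy-5,7-dimethoxy-8-(4-methoxybenzyl)-2-(4-methoxyphenyl)-4H-chromen-4-one
Product: 20 8-C-p-hydroxybenzylkaempferol [3,5,7-trihydroxy-8-(4-hydroxybenzyl)-2-(4-hydroxyphenyl)-4H-chromen-4-one]
Conditions: BBr3 (excess), CH2Cl2, −78 °C → rt; then H2O
Reagents that add atoms: none
Why: Lewis-acid ether cleavage, in which BBr3 coordinates each methoxy oxygen and bromide removes the methyl group by SN2 substitution, boron chelation of the C4 carbonyl keeping ring A electron-poor so that the C8 benzyl group should neither migrate nor leave, and water hydrolysing the aryl borates to the target.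

**Compound list**

1 | 2-hydroxy-4,6-dimethoxybenzaldehyde | O=Cc1c(O)cc(OC)cc1OC | starting material
2 | 4-methoxyphenylmagnesium bromide | COc1ccc([Mg]Br)cc1 | starting material
3 | racemic 2-[hydroxy(4-methoxyphenyl)methyl]-3,5-dimethoxyphenol | COc1ccc(C(O)c2c(O)cc(OC)cc2OC)cc1 | intermediate
4 | 3,5-dimethoxy-2-(4-methoxybenzyl)phenol | COc1ccc(Cc2c(O)cc(OC)cc2OC)cc1 | intermediate
5 | 3,5-dimethoxy-2-(4-methoxybenzyl)phenyl N-isopropylcarbamate | COc1ccc(Cc2c(OC(=O)NC(C)C)cc(OC)cc2OC)cc1 | intermediate
6 | 3,5-dimethoxy-2-(4-methoxybenzyl)phenyl N-(tert-butyldimethylsilyl)-N-isopropylcarbamate (not isolated) | COc1ccc(Cc2c(OC(=O)N(C(C)C)[Si](C)(C)C(C)(C)C)cc(OC)cc2OC)cc1 | intermediate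
7 | 2-lithio-3,5-dimethoxy-6-(4-methoxybenzyl)phenyl N-(tert-butyldimethylsilyl)-N-isopropylcarbamate (not isolated) | COc1ccc(Cc2c(OC(=O)N(C(C)C)[Si](C)(C)C(C)(C)C)c([Li])c(OC)cc2OC)cc1 | intermediate
8 | 3,5-dimethoxy-2-(4-methoxybenzyl)-6-(trimethylsilyl)phenyl N-(tert-butyldimethylsilyl)-N-isopropylcarbamate (not isolated) | COc1ccc(Cc2c(OC(=O)N(C(C)C)[Si](C)(C)C(C)(C)C)c([Si](C)(C)C)c(OC)cc2OC)cc1 | intermediate
9 | 3,5-dimethoxy-2-(4-methoxybenzyl)-6-(trimethylsilyl)phenyl N-isopropylcarbamate | COc1ccc(Cc2c(OC(=O)NC(C)C)c([Si](C)(C)C)c(OC)cc2OC)cc1 | intermediate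
10 | 3,5-dimethoxy-2-(4-methoxybenzyl)-6-(trimethylsilyl)phenol (not isolated; present as its DBU-H salt) | COc1ccc(Cc2c(O)c([Si](C)(C)C)c(OC)cc2OC)cc1 | intermediate
11 | 3,5-dimethoxy-2-(4-methoxybenzyl)-6-(trimethylsilyl)phenyl trifluoromethanesulfonate | COc1cc(OC)c([Si](C)(C)C)c(OS(=O)(=O)C(F)(F)F)c1Cc1ccc(OC)cc1 | intermediate
12 | 3-(4-methoxyphenyl)propiolic acid | COc1ccc(C#CC(=O)O)cc1 | starting material
13 | 4,6-dimethoxy-3-(4-methoxybenzyl)-1,2-didehydrobenzene (aryne, not isolated) | COC1=CC(OC)=C(Cc2ccc(OC)cc2)C#C1 | intermediate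
14 | 2-cesio-3,5-dimethoxy-6-(4-methoxybenzyl)phenyl 3-(4-methoxyphenyl)prop-2-ynoate (not isolated) | COc1ccc(cc1)C#CC(=O)Oc1c(Cc2ccc(OC)cc2)c(OC)cc(OC)c1[Cs] | intermediate
15 | 1-[2-hydroxy-4,6-dimethoxy-3-(4-methoxybenzyl)phenyl]-3-(4-methoxyphenyl)prop-2-yn-1-one (not isolated; present as its phenoxide) | COc1ccc(C#CC(=O)c2c(OC)cc(OC)c(Cc3ccc(OC)cc3)c2O)cc1 | intermediate
16 | 5,7-dimethoxy-8-(4-methoxybenzyl)-2-(4-methoxyphenyl)-4H-chromen-4-one | COc1ccc(-c2cc(=O)c3c(OC)cc(OC)c(Cc4ccc(OC)cc4)c3o2)cc1 | intermediate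
17 | 3-lithio-5,7-dimethoxy-8-(4-methoxybenzyl)-2-(4-methoxyphenyl)-4H-chromen-4-one (not isolated) | COc1ccc(-c2oc3c(Cc4ccc(OC)cc4)c(OC)cc(OC)c3c(=O)c2[Li])cc1 | intermediate
18 | dimethyl [5,7-dimethoxy-8-(4-methoxybenzyl)-2-(4-methoxyphenyl)-4-oxo-4H-chromen-3-yl]boronate (not isolated) | COc1ccc(-c2oc3c(Cc4ccc(OC)cc4)c(OC)cc(OC)c3c(=O)c2B(OC)OC)cc1 | intermediate
19 | 3-hydroxy-5,7-dimethoxy-8-(4-methoxybenzyl)-2-(4-methoxyphenyl)-4H-chromen-4-one | COc1ccc(-c2oc3c(Cc4ccc(OC)cc4)c(OC)cc(OC)c3c(=O)c2O)cc1 | intermediate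
20 | 8-C-p-hydroxybenzylkaempferol | O=c1c(O)c(-c2ccc(O)cc2)oc2c(Cc3ccc(O)cc3)c(O)cc(O)c12 | target

**Totals**

Total step count: 8 steps.
Longest linear sequence: 8 steps (1 → 20); the route is linear, with 2 and 12 bought.

**Steps most likely to fail**

1. Step 6 (key step). What may go wrong:
- protonation of aryl anion 14 before the acyl shift, so that the sequence stalls at the aryl ester;
- decarboxylation of the propiolate at 125 °C;
- erosion of the aryne regioselectivity through steric pressure from the C8 benzyl group;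
- 5-exo closure of 15 to the aurone.

Fallback, from 4 back to 16, by chalcone chemistry. C-Acetylation of phenol 4 ortho to the hydroxyl (Ac2O, BF3·OEt2, then hydrolysis of the boron chelate) should give 1-[2-hydroxy-4,6-dimethoxy-3-(4-methoxybenzyl)phenyl]ethan-1-one F1. Claisen–Schmidt condensation of it with 4-methoxybenzaldehyde (KOH, EtOH) should give (E)-1-[2-hydroxy-4,6-dimethoxy-3-(4-methoxybenzyl)phenyl]-3-(4-methoxyphenyl)prop-2-en-1-one F2. Oxidative cyclisation (iodine cat., DMSO, 130 °C) should then return to flavone 16. Here too only one hydroxyl is free, so the 8-benzyl pattern is fixed.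

2. Step 7. What may go wrong: competing deprotonation of the diarylmethane CH2, ring-opening of 3-lithioflavone 17 by β-elimination of the phenoxide, or incomplete borylation.

Fallback, from 16 back to 19, by electrophilic oxygen transfer. Dimethyldioxirane (acetone/CH2Cl2, 0 °C → rt) should epoxidise the C2–C3 double bond to racemic cis-2,3-epoxy-5,7-dimethoxy-8-(4-methoxybenzyl)-2-(4-methoxyphenyl)chroman-4-one F3. Catalytic p-toluenesulfonic acid in CH2Cl2 should open and tautomerise the epoxide to flavonol 19.

3. Step 4. What may go wrong: lateral lithiation at the diarylmethane CH2 ortho to the carbamate, followed by carbamoyl migration, or an anionic Fries shift of 7 on warming.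

Fallback, from 4 back to 11, by halogen–metal exchange with no carbamate. Amine-catalysed ortho-bromination of 4 (N-bromosuccinimide, iPr2NH cat., CH2Cl2) should give 2-bromo-3,5-dimethoxy-6-(4-methoxybenzyl)phenol F4. O-Silylation with hexamethyldisilazane should give [2-bromo-3,5-dimethoxy-6-(4-methoxybenzyl)phenoxy]trimethylsilane F5. Bromine–lithium exchange with n-BuLi (THF, −78 °C) should give [2-lithio-3,5-dimethoxy-6-(4-methoxybenzyl)phenoxy]trimethylsilane F6, which should undergo retro-Brook O-to-C silyl migration to the ArOLi salt of 10. Tf2O at −78 °C should then give silyl triflate 11.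

**Further compounds**

F1 | step 6 | 1-[2-hydroxy-4,6-dimethoxy-3-(4-methoxybenzyl)phenyl]ethan-1-one | CC(=O)c1c(O)c(Cc2ccc(OC)cc2)c(OC)cc1OC
F2 | step 6 | (E)-1-[2-hydroxy-4,6-dimethoxy-3-(4-methoxybenzyl)phenyl]-3-(4-methoxyphenyl)prop-2-en-1-one | COc1ccc(/C=C/C(=O)c2c(O)c(Cc3ccc(OC)cc3)c(OC)cc2OC)cc1
F3 | step 7 | racemic cis-2,3-epoxy-5,7-dimethoxy-8-(4-methoxybenzyl)-2-(4-methoxyphenyl)chroman-4-one (one enantiomer drawn) | COc1ccc(cc1)[C@@]23O[C@@H]2C(=O)c2c(OC)cc(OC)c(Cc4ccc(OC)cc4)c2O3
F4 | step 4 | 2-bromo-3,5-dimethoxy-6-(4-methoxybenzyl)phenol | COc1ccc(Cc2c(O)c(Br)c(OC)cc2OC)cc1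
F5 | step 4 | [2-bromo-3,5-dimethoxy-6-(4-methoxybenzyl)phenoxy]trimethylsilane | COc1ccc(Cc2c(O[Si](C)(C)C)c(Br)c(OC)cc2OC)cc1
F6 | step 4 | [2-lithio-3,5-dimethoxy-6-(4-methoxybenzyl)phenoxy]trimethylsilane | COc1ccc(Cc2c(O[Si](C)(C)C)c([Li])c(OC)cc2OC)cc1
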